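**Retrosynthetic overview**

1. Target 17 comes from its 3'-O-methoxymethyl ether 16 by acid methanolysis.
2. The strategy rests on ring A being an acylphloroglucinol: C4a carries the C4 acyl carbon and lies between the oxygen-bearing C5 and C8a, with C7 also oxygenated and C6 prenylated. The C4a–C5 bond is therefore cut by a retro-Claisen to the pyranone-bound β-keto ester 14, in which O1 already sits on C8a, C2 is already (S) and the C6 prenyl group is on the carbon between C5 and C7.
3. Ring C of 14 (a 2,3-dihydro-4H-pyran-4-one) comes from cyclodehydration of the δ-hydroxy triketo ester 13. Compound 13 is cut at C4–C4a into the (S)-β-hydroxy Weinreb amide 8 and the trianion of diketo ester 12.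
4. Amide 8 comes from ring B aldehyde 4 (aldol, oxidation, asymmetric transfer hydrogenation), and 4 from bromophenol 1 (MOM protection, Stille prenylation). Ester 12 comes from methyl acetoacetate, prenyl bromide and N-methoxy-N-methylacetamide.
5. Ring order: ring B is bought, ring C is closed in step 8, ring A is closed and aromatized in step 9.

Key step: step 9

Assumption: compounds 12 to 15 are written as keto tautomers; each should exist largely enolized (13 partly as its cyclic hemiketal) and as a mixture at the labile prenyl-bearing carbon, which becomes planar in 16.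

**Route**

Step 1
Reactants: 1 2-bromo-3-hydroxy-4-methoxybenzaldehyde
Product: 2 2-bromo-4-methoxy-3-(methoxymethoxy)benzaldehyde
Conditions: MOMCl, i-Pr2NEt, CH2Cl2, 0 °C to rt
Reagents that add atoms: chloromethyl methyl ether, COCCl
Why: Williamson-type O-alkylation of the phenoxide by the reactive α-chloro ether; the aldehyde and the aryl bromide are inert under amine base.

Step 2
Reactants: 2 2-bromo-4-methoxy-3-(methoxymethoxy)benzaldehyde; 3 tributyl(3-methylbut-2-en-1-yl)stannane
Product: 4 4-methoxy-3-(methoxymethoxy)-2-(3-methylbut-2-en-1-yl)benzaldehyde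
Conditions: Pd(PPh3)4 (5 mol %), degassed DMF, 90 °C
Reagents that add atoms: none
Why: Migita–Kosugi–Stille coupling, in which zerovalent palladium inserts into the C–Br bond activated by the ortho formyl group and the allyl-palladium intermediate should couple at its unsubstituted CH2 terminus to give the linear prenyl arene.

Step 3
Reactants: 4 4-methoxy-3-(methoxymethoxy)-2-(3-methylbut-2-en-1-yl)benzaldehyde; 5 N-methoxy-N-methylacetamide
Product: 6 rac-3-hydroxy-N-methoxy-3-[4-methoxy-3-(methoxymethoxy)-2-(3-methylbut-2-en-1-yl)phenyl]-N-methylpropanamide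
Conditions: 5, LiN(i-Pr)2 (LDA), THF, −78 °C; then 4, −78 °C; AcOH quench at −78 °C
Reagents that add atoms: none
Why: Aldol addition of the lithium enolate of the Weinreb acetamide, stable at −78 °C, to the aldehyde; the carbinol centre is formed racemic on purpose because step 4 erases it.

Step 4
Reactants: 6 rac-3-hydroxy-N-methoxy-3-[4-methoxy-3-(methoxymethoxy)-2-(3-methylbut-2-en-1-yl)phenyl]-N-methylpropanamide
Product: 7 N-methoxy-3-[4-methoxy-3-(methoxymethoxy)-2-(3-methylbut-2-en-1-yl)phenyl]-N-methyl-3-oxopropanamide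
Conditions: activated MnO2 (excess), CH2Cl2, rt
Reagents that add atoms: none
Why: MnO2 oxidation is selective for the electron-rich benzylic alcohol and should leave the trisubstituted alkene, the MOM ether and the Weinreb amide untouched.

Step 5
Reactants: 7 N-methoxy-3-[4-methoxy-3-(methoxymethoxy)-2-(3-methylbut-2-en-1-yl)phenyl]-N-methyl-3-oxopropanamide
Product: 8 (3S)-3-hydroxy-N-methoxy-3-[4-methoxy-3-(methoxymethoxy)-2-(3-methylbut-2-en-1-yl)phenyl]-N-methylpropanamide
Conditions: RuCl(p-cymene)[(S,S)-TsDPEN] (1 mol %), HCO2H/Et3N (5:2), DMF, 30 °C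
Reagents that add atoms: none
Why: Noyori–Ikariya asymmetric transfer hydrogenation of an aryl ketone; the (S,S)-TsDPEN ligand delivers hydride in the same sense as for acetophenone to (S)-1-phenylethanol, and since aryl ranks above CH2 this sets the (S) carbinol that becomes C2.

Step 6
Reactants: 9 methyl acetoacetate; 10 1-bromo-3-methylbut-2-ene
Product: 11 methyl 2-acetyl-5-methylhex-4-enoate
Conditions: NaH, THF, 0 °C; then 10 (0.9 equiv), 0 °C to rt
Reagents that add atoms: none
Why: Acetoacetic ester C-alkylation of the sodium enolate by an allylic bromide; a slight excess of 9 limits dialkylation.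

Step 7
Reactants: 11 methyl 2-acetyl-5-methylhex-4-enoate; 5 N-methoxy-N-methylacetamide
Product: 12 methyl 2-(3-methylbut-2-en-1-yl)-3,5-dioxohexanoate
Conditions: NaH, THF, 0 °C; n-BuLi, 0 °C; then 5, −78 to 0 °C; AcOH quench
Reagents that add atoms: none
Why: γ-Acylation of the β-keto ester 1,3-dianion (Claisen-type condensation) at its terminal carbon; the chelated tetrahedral adduct of the Weinreb amide stops the reaction at the ketone.

Step 8
Reactants: 12 methyl 2-(3-methylbut-2-en-1-yl)-3,5-dioxohexanoate; 8 (3S)-3-hydroxy-N-methoxy-3-[4-methoxy-3-(methoxymethoxy)-2-(3-methylbut-2-en-1-yl)phenyl]-N-methylpropanamide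
Product: 14 methyl 4-[(2S)-2-[4-methoxy-3-(methoxymethoxy)-2-(3-methylbut-2-en-1-yl)phenyl]-4-oxo-3,4-dihydro-2H-pyran-6-yl]-2-(3-methylbut-2-en-1-yl)-3-oxobutanoate, via hydroxy triketo ester 13 (not isolated)
Conditions: 12 (2.2 equiv), LiN(i-Pr)2 (6.8 equiv), THF, −78 to 0 °C; lithium alkoxide of 8 (8, LiN(i-Pr)2 1.0 equiv, THF, −78 °C) added at −78 °C, then to 0 °C; AcOH, −78 °C; crude 13, TsOH·H2O (10 mol %), 4 Å MS, CH2Cl2, 0 °C to rt
Reagents that add atoms: none
Why: Claisen-type acylation of a β-dicarbonyl polyanion at its terminal carbanion by a Weinreb amide whose C2 alkoxide cannot β-eliminate, then acid-catalysed hemiketalization of the δ-hydroxy-β-diketone onto C8a and dehydration to the dihydropyranone; the C2–O bond is never broken, so the (S) centre is carried through.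

Step 9
Reactants: 14 methyl 4-[(2S)-2-[4-methoxy-3-(methoxymethoxy)-2-(3-methylbut-2-en-1-yl)phenyl]-4-oxo-3,4-dihydro-2H-pyran-6-yl]-2-(3-methylbut-2-en-1-yl)-3-oxobutanoate
Product: 16 (2S)-5,7-dihydroxy-2-[4-methoxy-3-(methoxymethoxy)-2-(3-methylbut-2-en-1-yl)phenyl]-6-(3-methylbut-2-en-1-yl)-2,3-dihydro-4H-chromen-4-one, via chromenetrione 15 (not isolated)
Conditions: Mg(OMe)2 (3 equiv), THF/MeOH, 0 °C to rt, argon; cold 0.5 M aq. HCl quench
Reagents that add atoms: none
Why: Proposed new method: Mg(OMe)2 reversibly deprotonates 14 at C6 and at C8; the C8 anion is a dienolate running through C8a=C4a to the C4 carbonyl, and its C4a terminus should add to the methyl ester held by magnesium in a six-membered chelate with the C7 oxygen, after which loss of methoxide gives trione 15 and two enolizations give the aromatic 5,7-diol 16. The closest known reaction type is the magnesium alkoxide Claisen cyclization of open-chain 3,5,7-triketo esters and of pyrone-bound polyketides to acylphloroglucinols; new here is a 2,3-dihydro-4H-pyran-4-one as the carrier of the nucleophilic carbon. Ring A closes by C4a–C5 bond formation in a 6-(enolexo)-exo-trig mode. No stereocentre is formed; C2 should survive because its C–O bond is not involved and the C3 hydrogens are far less acidic than those at C6 and C8, so retro-oxa-Michael opening should be slow under weakly basic, chelating conditions. The step needs the Claisen mode to win over lactonization and aldol modes: the ring oxygen already occupies the C8a enol so no pyrone can form, an aldol of C6 onto C4 would create a quaternary C6 that cannot dehydrate to an arene and should revert, and only the Claisen adduct is drained irreversibly by aromatization.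

Step 10
Reactants: 16 (2S)-5,7-dihydroxy-2-[4-methoxy-3-(methoxymethoxy)-2-(3-methylbut-2-en-1-yl)phenyl]-6-(3-methylbut-2-en-1-yl)-2,3-dihydro-4H-chromen-4-one
Product: 17 (2S)-5,7-dihydroxy-2-[3-hydroxy-4-methoxy-2-(3-methylbut-2-en-1-yl)phenyl]-6-(3-methylbut-2-en-1-yl)-2,3-dihydro-4H-chromen-4-one
Conditions: 3 M aq. HCl, MeOH, rt to 40 °C, short reaction time
Reagents that add atoms: none
Why: Acid-catalysed acetal exchange of the aryl methoxymethyl ether with methanol; under these mild conditions the prenyl groups should not cyclize onto the neighbouring phenols and the flavanone, which opens under base rather than acid, should keep its C2 configuration.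

**Compound list**

1 | 2-bromo-3-hydroxy-4-methoxybenzaldehyde | COc1ccc(C=O)c(Br)c1O | starting material
2 | 2-bromo-4-methoxy-3-(methoxymethoxy)benzaldehyde | COc1ccc(C=O)c(Br)c1OCOC | intermediate
3 | tributyl(3-methylbut-2-en-1-yl)stannane | CCCC[Sn](CCCC)(CCCC)CC=C(C)C | starting material
4 | 4-methoxy-3-(methoxymethoxy)-2-(3-methylbut-2-en-1-yl)benzaldehyde | COc1ccc(C=O)c(CC=C(C)C)c1OCOC | intermediate
5 | N-methoxy-N-methylacetamide | CC(=O)N(C)OC | starting material
6 | rac-3-hydroxy-N-methoxy-3-[4-methoxy-3-(methoxymethoxy)-2-(3-methylbut-2-en-1-yl)phenyl]-N-methylpropanamide | COc1ccc(C(O)CC(=O)N(C)OC)c(CC=C(C)C)c1OCOC | intermediate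
7 | N-methoxy-3-[4-methoxy-3-(methoxymethoxy)-2-(3-methylbut-2-en-1-yl)phenyl]-N-methyl-3-oxopropanamide | COc1ccc(C(=O)CC(=O)N(C)OC)c(CC=C(C)C)c1OCOC | intermediate
8 | (3S)-3-hydroxy-N-methoxy-3-[4-methoxy-3-(methoxymethoxy)-2-(3-methylbut-2-en-1-yl)phenyl]-N-methylpropanamide | COc1ccc([C@@H](O)CC(=O)N(C)OC)c(CC=C(C)C)c1OCOC | intermediate
9 | methyl acetoacetate | COC(=O)CC(C)=O | starting material
10 | 1-bromo-3-methylbut-2-ene | CC(C)=CCBr | starting material
11 | methyl 2-acetyl-5-methylhex-4-enoate | COC(=O)C(CC=C(C)C)C(C)=O | intermediate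
12 | methyl 2-(3-methylbut-2-en-1-yl)-3,5-dioxohexanoate | COC(=O)C(CC=C(C)C)C(=O)CC(C)=O | intermediate
13 | methyl (9S)-9-hydroxy-9-[4-methoxy-3-(methoxymethoxy)-2-(3-methylbut-2-en-1-yl)phenyl]-2-(3-methylbut-2-en-1-yl)-3,5,7-trioxononanoate (both C2 epimers) | COc1ccc([C@@H](O)CC(=O)CC(=O)CC(=O)C(CC=C(C)C)C(=O)OC)c(CC=C(C)C)c1OCOC | intermediate
14 | methyl 4-[(2S)-2-[4-methoxy-3-(methoxymethoxy)-2-(3-methylbut-2-en-1-yl)phenyl]-4-oxo-3,4-dihydro-2H-pyran-6-yl]-2-(3-methylbut-2-en-1-yl)-3-oxobutanoate (both epimers at butanoate C2) | COc1ccc([C@@H]2CC(=O)C=C(CC(=O)C(CC=C(C)C)C(=O)OC)O2)c(CC=C(C)C)c1OCOC | intermediate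
15 | (2S)-2-[4-methoxy-3-(methoxymethoxy)-2-(3-methylbut-2-en-1-yl)phenyl]-6-(3-methylbut-2-en-1-yl)-2,3-dihydro-4aH-chromene-4,5,7(6H)-trione (epimers at C4a and C6) | COc1ccc([C@@H]2CC(=O)C3C(=O)C(CC=C(C)C)C(=O)C=C3O2)c(CC=C(C)C)c1OCOC | intermediate
16 | (2S)-5,7-dihydroxy-2-[4-methoxy-3-(methoxymethoxy)-2-(3-methylbut-2-en-1-yl)phenyl]-6-(3-methylbut-2-en-1-yl)-2,3-dihydro-4H-chromen-4-one | COc1ccc([C@@H]2CC(=O)c3c(cc(O)c(CC=C(C)C)c3O)O2)c(CC=C(C)C)c1OCOC | intermediate
17 | (2S)-5,7-dihydroxy-2-[3-hydroxy-4-methoxy-2-(3-methylbut-2-en-1-yl)phenyl]-6-(3-methylbut-2-en-1-yl)-2,3-dihydro-4H-chromen-4-one (CNP0306216.1) | COc1ccc([C@@H]2CC(=O)c3c(cc(O)c(CC=C(C)C)c3O)O2)c(CC=C(C)C)c1O | target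

**Step count**

Total: 10 steps. Longest linear sequence: 8 steps (1, 2, 3, 4, 5, 8, 9, 10); steps 6 and 7 build the second fragment.

**Steps most likely to fail**

Step 9 (proposed new method). Three processes may defeat it. The C4a dienolate may fail to attack an ester whose neighbouring C6 is largely enolized. Methoxide may add to C8a and open ring C by addition–elimination. The product may lose its C2 configuration by base-induced opening to the chalcone and reclosure.

The fallback uses known chemistry and brings ring A in as an intact phloroglucinol. Commercial 2',4',6'-trihydroxyacetophenone is C-prenylated with 10 (DBU, THF) to 1-[2,4,6-trihydroxy-3-(3-methylbut-2-en-1-yl)phenyl]ethan-1-one F1. This is protected (NaH, MOMCl, DMF) as 1-[2,4,6-tris(methoxymethoxy)-3-(3-methylbut-2-en-1-yl)phenyl]ethan-1-one F2. Claisen–Schmidt condensation of F2 with aldehyde 4 (KOH, EtOH/H2O, rt) should give (E)-3-[4-methoxy-3-(methoxymethoxy)-2-(3-methylbut-2-en-1-yl)phenyl]-1-[2,4,6-tris(methoxymethoxy)-3-(3-methylbut-2-en-1-yl)phenyl]prop-2-en-1-one F3. HCl in MeOH removes the four MOM groups to give (E)-3-[3-hydroxy-4-methoxy-2-(3-methylbut-2-en-1-yl)phenyl]-1-[2,4,6-trihydroxy-3-(3-methylbut-2-en-1-yl)phenyl]prop-2-en-1-one F4. NaOAc in refluxing EtOH closes ring C by oxa-Michael addition to rac-5,7-dihydroxy-2-[3-hydroxy-4-methoxy-2-(3-methylbut-2-en-1-yl)phenyl]-6-(3-methylbut-2-en-1-yl)-2,3-dihydro-4H-chromen-4-one F5. The regioisomer rac-5,7-dihydroxy-2-[3-hydroxy-4-methoxy-2-(3-methylbut-2-en-1-yl)phenyl]-8-(3-methylbut-2-en-1-yl)-2,3-dihydro-4H-chromen-4-one F6 should form alongside and is removed by chromatography. Preparative HPLC of F5 on an amylose tris(3,5-dimethylphenylcarbamate) phase then delivers 17. This fallback sets out from 4 and rejoins the route at 17; it gives up the regio- and stereocontrol that the pyranone precursor provides.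

Step 8. Three processes may defeat it. Proton transfer from the amide to the trianion may compete with acylation. The free triketo ester 13 may lactonize to a pyrone before the acid step. Acid may dehydrate the benzylic carbinol to the dienone or cleave the MOM ether.

The fallback replaces acylation by aldol addition and oxidation. Amide 8 is silylated (TESCl, imidazole, DMF) to (3S)-N-methoxy-3-[4-methoxy-3-(methoxymethoxy)-2-(3-methylbut-2-en-1-yl)phenyl]-N-methyl-3-(triethylsilyloxy)propanamide F7. Reduction with i-Bu2AlH (THF, −78 °C) gives (3S)-3-[4-methoxy-3-(methoxymethoxy)-2-(3-methylbut-2-en-1-yl)phenyl]-3-(triethylsilyloxy)propanal F8. The trianion of 12 should add to F8 at −78 °C, where aldehyde addition outruns proton transfer, to give methyl (9S)-7-hydroxy-9-[4-methoxy-3-(methoxymethoxy)-2-(3-methylbut-2-en-1-yl)phenyl]-2-(3-methylbut-2-en-1-yl)-3,5-dioxo-9-(triethylsilyloxy)nonanoate F9. Dess–Martin periodinane oxidizes the new carbinol to methyl (9S)-9-[4-methoxy-3-(methoxymethoxy)-2-(3-methylbut-2-en-1-yl)phenyl]-2-(3-methylbut-2-en-1-yl)-3,5,7-trioxo-9-(triethylsilyloxy)nonanoate F10. HF·pyridine followed by catalytic TsOH·H2O removes the silyl group to 13 and closes the pyranone. This fallback sets out from 8 and rejoins at 14.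

Step 2. Three processes may defeat it. Oxidative addition at the doubly ortho-substituted bromide may be slow. Coupling may occur at the substituted allyl terminus to give the 1,1-dimethylallyl isomer. The stannane may transfer its allyl group to the aldehyde.

The fallback uses an aryl copper reagent instead of palladium. Aldehyde 2 is converted (HC(OMe)3, MeOH, cat. PPTS) to 2-bromo-1-(dimethoxymethyl)-4-methoxy-3-(methoxymethoxy)benzene F11. Bromine–lithium exchange (n-BuLi, THF, −78 °C), transmetalation with CuBr·SMe2 and SN2 alkylation by 10 should give 1-(dimethoxymethyl)-4-methoxy-3-(methoxymethoxy)-2-(3-methylbut-2-en-1-yl)benzene F12. PPTS in acetone/water releases the aldehyde. This fallback sets out from 2 and rejoins at 4.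

**Further compounds**

F1 | step 9 | 1-[2,4,6-trihydroxy-3-(3-methylbut-2-en-1-yl)phenyl]ethan-1-one | CC(=O)c1c(O)cc(O)c(CC=C(C)C)c1O
F2 | step 9 | 1-[2,4,6-tris(methoxymethoxy)-3-(3-methylbut-2-en-1-yl)phenyl]ethan-1-one | CC(=O)c1c(OCOC)cc(OCOC)c(CC=C(C)C)c1OCOC
F3 | step 9 | (E)-3-[4-methoxy-3-(methoxymethoxy)-2-(3-methylbut-2-en-1-yl)phenyl]-1-[2,4,6-tris(methoxymethoxy)-3-(3-methylbut-2-en-1-yl)phenyl]prop-2-en-1-one | COCOc1cc(OCOC)c(CC=C(C)C)c(OCOC)c1C(=O)/C=C/c1ccc(OC)c(OCOC)c1CC=C(C)C
F4 | step 9 | (E)-3-[3-hydroxy-4-methoxy-2-(3-methylbut-2-en-1-yl)phenyl]-1-[2,4,6-trihydroxy-3-(3-methylbut-2-en-1-yl)phenyl]prop-2-en-1-one | COc1ccc(/C=C/C(=O)c2c(O)cc(O)c(CC=C(C)C)c2O)c(CC=C(C)C)c1O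
F5 | step 9 | rac-5,7-dihydroxy-2-[3-hydroxy-4-methoxy-2-(3-methylbut-2-en-1-yl)phenyl]-6-(3-methylbut-2-en-1-yl)-2,3-dihydro-4H-chromen-4-one | COc1ccc(C2CC(=O)c3c(cc(O)c(CC=C(C)C)c3O)O2)c(CC=C(C)C)c1O
F6 | step 9 | rac-5,7-dihydroxy-2-[3-hydroxy-4-methoxy-2-(3-methylbut-2-en-1-yl)phenyl]-8-(3-methylbut-2-en-1-yl)-2,3-dihydro-4H-chromen-4-one | COc1ccc(C2CC(=O)c3c(O)cc(O)c(CC=C(C)C)c3O2)c(CC=C(C)C)c1O
F7 | step 8 | (3S)-N-methoxy-3-[4-methoxy-3-(methoxymethoxy)-2-(3-methylbut-2-en-1-yl)phenyl]-N-methyl-3-(triethylsilyloxy)propanamide | COc1ccc([C@@H](O[Si](CC)(CC)CC)CC(=O)N(C)OC)c(CC=C(C)C)c1OCOC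
F8 | step 8 | (3S)-3-[4-methoxy-3-(methoxymethoxy)-2-(3-methylbut-2-en-1-yl)phenyl]-3-(triethylsilyloxy)propanal | COc1ccc([C@@H](O[Si](CC)(CC)CC)CC=O)c(CC=C(C)C)c1OCOC
F9 | step 8 | methyl (9S)-7-hydroxy-9-[4-methoxy-3-(methoxymethoxy)-2-(3-methylbut-2-en-1-yl)phenyl]-2-(3-methylbut-2-en-1-yl)-3,5-dioxo-9-(triethylsilyloxy)nonanoate | COc1ccc([C@@H](O[Si](CC)(CC)CC)CC(O)CC(=O)CC(=O)C(CC=C(C)C)C(=O)OC)c(CC=C(C)C)c1OCOC
F10 | step 8 | methyl (9S)-9-[4-methoxy-3-(methoxymethoxy)-2-(3-methylbut-2-en-1-yl)phenyl]-2-(3-methylbut-2-en-1-yl)-3,5,7-trioxo-9-(triethylsilyloxy)nonanoate | COc1ccc([C@@H](O[Si](CC)(CC)CC)CC(=O)CC(=O)CC(=O)C(CC=C(C)C)C(=O)OC)c(CC=C(C)C)c1OCOC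
F11 | step 2 | 2-bromo-1-(dimethoxymethyl)-4-methoxy-3-(methoxymethoxy)benzene | COc1ccc(C(OC)OC)c(Br)c1OCOC
F12 | step 2 | 1-(dimethoxymethyl)-4-methoxy-3-(methoxymethoxy)-2-(3-methylbut-2-en-1-yl)benzene | COc1ccc(C(OC)OC)c(CC=C(C)C)c1OCOC
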